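Abietane numbering is used throughout: C1–C3 is the propanoic acid chain (C3 the acid carbon), C4 the isopropenyl carbon, C5–C10 ring B with the ketone at C7, and C8, C9, C11–C14 ring C.

## The problem

Compound 23 is a 3,4-seco-abietane. Ring A is opened to a propanoic acid chain on C10 and an isopropenyl group on C5, leaving a tetralone in which ring B is fused through C8–C9 to a hexasubstituted benzene ring C. Ring C carries C11-OH, C12-OMe, C13-isopropyl and C14-OH in a fixed order, so three oxygens and one alkyl group must be placed on adjacent carbons without regiochemical ambiguity. There are two stereocentres, the quaternary C10 (methyl, chain, aryl) and the adjacent tertiary C5, with the C10 methyl cis to the C5 isopropenyl group. Neither can be corrected by epimerisation (C10 has no hydrogen, C5 is β to the C7 ketone), so both must be set together and in absolute terms; the cis relation is what a suprafacial cycloaddition transfers from an E trisubstituted alkene. The fragile parts are the electron-rich 11,14-hydroquinone (oxidised by air to the quinone, fastest as its phenoxide), the isopropenyl group (protonation by strong acid leads to double-bond migration or lactonisation onto the acid), and the free acid. The enabling feature is that the C7 ketone sits on C8 next to the C14 hydroxyl while C11 carries the para hydroxyl. Rings B and C together are therefore a 5,8-dihydroxy-1-tetralone, the retron of a Michael–Dieckmann benzannulation across a C8=C9 enone, and that cut removes ring C in one operation and leaves a monocyclic enone holding the C7 oxygen and both stereocentres.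

## Retrosynthesis

**23 ⇒ 22.** No skeletal bond is cut; the C3 acid is carried as methyl ester 22 and released by base hydrolysis at the end. A tert-butyl ester would need acid, which endangers the isopropenyl group, and a free acid would pass through the base-mediated annulation as a carboxylate. The ester is also the form in which the chain is most simply built by olefination. The forward step only has to hydrolyse an unhindered ester while oxygen is kept from the hydroquinone.

**22 ⇒ 13 + 19.** Two bonds of ring C are cut, C9–C11 and C8–C14, giving enone 13 and sulfonyl butenolide 19. Cutting only C8–C14 (an electrocyclic closure) would require C7 at the alcohol level and a pre-formed C9–C11 bond; cutting ring B instead would carry a finished, oxidation-prone arene through all the stereochemical steps. The two-bond cut uses the C7 carbonyl as the activating group of the acceptor and delivers it unchanged. All four ring C substituents then come from a four-step butenolide whose polarity (nucleophilic at the sulfonyl carbon, electrophilic at the carbonyl) fixes their order. The forward reaction must achieve conjugate addition at C9, which is flanked by the quaternary C10, then acylation, sulfinate loss and aromatisation, without touching the side-chain ester.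

**13 ⇒ 11 ⇒ 10 ⇒ 8.** The C8=C9 double bond of 13 is traded for a C9 amino group and a C7 silyl enol ether (11), the masked form in which a 1-amino-3-silyloxydiene cycloadduct holds an enone. With the enone masked, the chain is cut at C1=C2 after restoring that unsaturation (10), leading back to aldehyde 8. The order matters: the side-chain enoate must be reduced before the ring enone exists, otherwise two conjugate acceptors compete. Forward, this is an olefination of a neopentyl aldehyde, a chemoselective 1,4-reduction and an acid-induced hydrolysis/β-elimination.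

**8 ⇒ 3 + 7.** C5–C6 and C9–C10 are cut in a Diels–Alder sense, giving dienal 3 and chiral aminosilyloxydiene 7. This one step forms the quaternary C10 and the adjacent C5, with their relative configuration dictated by the E alkene of 3. A stepwise conjugate addition/enolate alkylation on a cyclohexenone would place the carbonyl at C9 instead of C7. The precursors are acyclic and achiral apart from the recoverable auxiliary. The cycloaddition must engage the trisubstituted, formyl-bearing double bond of 3 endo and on one diene face.

**3 ⇒ 1 + 2, and 7 ⇒ 6 ⇒ 4 + 5.** The trisubstituted alkene of 3 (the future C5–C10 bond) is cut by Wittig logic into methacrolein 1 and formyl ylide 2; a crossed aldol would suffer from self-condensation and conjugate addition. Diene 7 is the O-silylated enolate of vinylogous amide 6, itself the condensation product of methoxyenone 4 and C2-symmetric pyrrolidine 5.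

**19 ⇒ 18 ⇒ 17 ⇒ 16 ⇒ 14.** The sulfone comes from sulfide 18 by oxidation, the sulfide from methyl tetronate 17 by C5 metalation and sulfenylation (cut C5–S), the tetronate from tetronic acid 16 by O-methylation, and 16 from keto ester 14 by γ-bromination and lactonisation (cut O–C5). The isopropyl group is already in 14, so the only regiochemical demands are O4- versus O2-methylation and C5- versus C3-functionalisation, both following the normal behaviour of tetronates.

## Roads not taken

**Alternative 1:** Ring B is cut at C5–C10 and C6–C7. Irradiating the ortho-formyl aryl lactone A1 would give a hydroxy-o-quinodimethane that adds endo to allyl (2E)-4-methylpenta-2,4-dienoate A2, giving cycloadduct A3. The merits are real: ring C is built by ordinary arene chemistry with no new annulation, the lactone tether fixes the geometry of the C10 diene terminus, and both stereocentres arise in the ring-forming step. In certainty of ring C assembly this road is better than the chosen one. Against it, C10 forms from a fully substituted diene terminus, so cycloaddition competes with reketonisation of the photoenol, and absolute control would rest on a chiral Lewis acid acting on a very hindered dienol. A3 also carries a C6 ester, a C7 alcohol, a C14 methyl ether and a lactone, each needing its own step, and A1 is a long arene synthesis. The chosen plan sets against it a single step after ring formation, no phenol protection, and stereocentres from a ground-state cycloaddition.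

**Alternative 2:** Ring C is cut at C8–C14 only. Heating the 4-alkenyl-4-hydroxycyclobutenone A4 would open the four-membered ring to a dienylketene, and 6π-electrocyclisation followed by enolisation gives hydroquinone A5. This ring synthesis is well established for fully substituted hydroquinones, runs under neutral conditions, has regiochemistry fixed by the cyclobutenone, and makes the hindered C9–C11 bond by carbonyl addition, not conjugate addition. On precedent for the ring-forming event it is the stronger road. Its cost lies around it: a C9 organometallic of ring B is needed next to the quaternary carbon, and C7 must travel as a protected alcohol with an extra stereocentre. After ring closure there remain desilylation, a benzylic oxidation that would also oxidise the free hydroquinone, and acidic tert-butyl ester cleavage beside the isopropenyl group. The chosen plan sets convergence and a ketone that needs no redox adjustment against this, and accepts a less tested annulation.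

**Alternative 3:** No ring is cut; C4–C5 and C10–C1 are disconnected. A chiral copper catalyst (CuBr·SMe2 with a ferrocenyl diphosphine) would add isopropenylmagnesium bromide A7 to 2-methylcyclohex-2-en-1-one A6, and the magnesium enolate would be trapped with tert-butyl prop-2-enoate A8 anti to the isopropenyl group to give ketone A9. This sets both stereocentres and the whole chain in one flask from three commodity chemicals, clearly faster than the six steps spent here on 13. However, A9 has its oxygen at C9 and no C8=C9 unsaturation. Ring C would have to be built on a ketone flanked by the quaternary carbon, and C7 oxidised late next to an electron-rich arene and an allylic isopropenyl group, or the carbonyl transposed over several steps. Enantioselective alkenyl addition to an α-substituted enone followed by a quaternising Michael trap is also among the less secure cases of this chemistry. The chosen plan sets against the speed of A9 an enone that maps directly onto the annulation.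

Key step: step 12

Assumption: the (2R,5R) auxiliary is taken to direct the dienophile to the diene face that gives the (1S,2R,6S) cycloadduct 8; this sense of induction is not derived here, and if it proves opposite the (2S,5S)-pyrrolidine is used with nothing else changed.

## Route

Step 1
Reactants: 1 methacrolein (2-methylprop-2-enal); 2 2-(triphenyl-λ5-phosphanylidene)propanal
Product: 3 (2E)-2,4-dimethylpenta-2,4-dienal
Conditions: toluene, 80 °C, sealed vessel, excess 1; distillation
Reagents that add atoms: none
Why: Wittig olefination with a stabilised formyl ylide, which gives the E trisubstituted alkene; the product dienal is less electrophilic than 1 and does not react again with this weakly nucleophilic ylide.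

Step 2
Reactants: 4 (3E)-4-methoxybut-3-en-2-one; 5 (2R,5R)-2,5-diphenylpyrrolidine
Product: 6 (3E)-4-[(2R,5R)-2,5-diphenylpyrrolidin-1-yl]but-3-en-2-one
Conditions: MeOH, rt to 40 °C
Reagents that add atoms: none
Why: Addition–elimination at the β-carbon of a vinylogous ester (amine adds, methanol leaves) gives the vinylogous amide; the pyrrolidine stereocentres are not involved.

Step 3
Reactants: 6 (3E)-4-[(2R,5R)-2,5-diphenylpyrrolidin-1-yl]but-3-en-2-one
Product: 7 (2R,5R)-1-[(1E)-3-{[tert-butyl(dimethyl)silyl]oxy}buta-1,3-dien-1-yl]-2,5-diphenylpyrrolidine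
Conditions: KN(SiMe3)2, THF, −78 °C; TBSCl, −78 °C to rt
Reagents that add atoms: tert-butyl(chloro)dimethylsilane (TBSCl), CC(C)(C)[Si](C)(C)Cl
Why: Kinetic deprotonation of the methyl ketone and O-silylation of the cross-conjugated enolate, the standard preparation of 1-amino-3-silyloxybutadienes; the E enamine geometry is retained.

Step 4
Reactants: 3 (2E)-2,4-dimethylpenta-2,4-dienal; 7 (2R,5R)-1-[(1E)-3-{[tert-butyl(dimethyl)silyl]oxy}buta-1,3-dien-1-yl]-2,5-diphenylpyrrolidine
Product: 8 (1S,2R,6S)-4-{[tert-butyl(dimethyl)silyl]oxy}-2-[(2R,5R)-2,5-diphenylpyrrolidin-1-yl]-1-methyl-6-(prop-1-en-2-yl)cyclohex-3-ene-1-carbaldehyde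
Conditions: toluene, rt to 50 °C; crude product used directly
Reagents that add atoms: none
Why: Normal-demand Diels–Alder reaction of a 1-amino-3-silyloxybutadiene with an α-substituted enal: the CH2 terminus of 7 bonds to the β-carbon of 3 (C5–C6) and the amino-bearing terminus to the α-carbon (C9–C10), formyl endo, so amine and formyl end up cis. The E geometry of 3 is transferred suprafacially and places the C10 methyl cis to the C5 isopropenyl group. The absolute configuration of C5 and C10 follows from the diene face left open by the phenyl groups of the C2-symmetric pyrrolidine combined with the endo mode; the C9 centre is temporary.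

Step 5
Reactants: 8 (1S,2R,6S)-4-{[tert-butyl(dimethyl)silyl]oxy}-2-[(2R,5R)-2,5-diphenylpyrrolidin-1-yl]-1-methyl-6-(prop-1-en-2-yl)cyclohex-3-ene-1-carbaldehyde; 9 methyl 2-(dimethoxyphosphoryl)acetate (trimethyl phosphonoacetate)
Product: 10 methyl (2E)-3-[(1S,2R,6S)-4-{[tert-butyl(dimethyl)silyl]oxy}-2-[(2R,5R)-2,5-diphenylpyrrolidin-1-yl]-1-methyl-6-(prop-1-en-2-yl)cyclohex-3-en-1-yl]prop-2-enoate
Conditions: NaH, THF, 0 °C to 40 °C
Reagents that add atoms: none
Why: Horner–Wadsworth–Emmons olefination to the E enoate; the aldehyde has no α-hydrogen, so C10 cannot epimerise, and the silyl enol ether and tertiary amine are inert to the sodium phosphonate.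

Step 6
Reactants: 10 methyl (2E)-3-[(1S,2R,6S)-4-{[tert-butyl(dimethyl)silyl]oxy}-2-[(2R,5R)-2,5-diphenylpyrrolidin-1-yl]-1-methyl-6-(prop-1-en-2-yl)cyclohex-3-en-1-yl]prop-2-enoate
Product: 11 methyl 3-[(1S,2R,6S)-4-{[tert-butyl(dimethyl)silyl]oxy}-2-[(2R,5R)-2,5-diphenylpyrrolidin-1-yl]-1-methyl-6-(prop-1-en-2-yl)cyclohex-3-en-1-yl]propanoate
Conditions: Cu(OAc)2·H2O (5 mol %), 1,2-bis(diphenylphosphino)benzene (5 mol %), (EtO)2MeSiH, tBuOH, toluene, rt
Reagents that add atoms: none
Why: CuH-catalysed 1,4-reduction of the enoate (hydrocupration, protonation of the copper enolate by tBuOH, turnover by the silane); the isopropenyl group, silyl enol ether and amine are not substrates for CuH, and the ring enone is still masked, so there is only one conjugate acceptor.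

Step 7
Reactants: 11 methyl 3-[(1S,2R,6S)-4-{[tert-butyl(dimethyl)silyl]oxy}-2-[(2R,5R)-2,5-diphenylpyrrolidin-1-yl]-1-methyl-6-(prop-1-en-2-yl)cyclohex-3-en-1-yl]propanoate
Product: 13 methyl 3-[(1R,6S)-1-methyl-4-oxo-6-(prop-1-en-2-yl)cyclohex-2-en-1-yl]propanoate, via β-amino ketone 12 (not isolated)
Conditions: 48% aq. HF, MeCN, 0 °C to rt; aq. NaHCO3; auxiliary 5 recovered by acid–base extraction
Reagents that add atoms: none
Why: Cleavage of the silyl enol ether gives β-amino ketone 12, whose protonated amine is lost by β-elimination through the enol to give the conjugated enone. C5 and C10 are untouched; the C10 descriptor changes from S to R only because the ranking of its neighbours changes.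

Step 8
Reactants: 14 ethyl 2-acetyl-3-methylbutanoate (ethyl 2-isopropylacetoacetate)
Product: 16 4-hydroxy-3-(propan-2-yl)furan-2(5H)-one (3-isopropyltetronic acid), via ethyl 4-bromo-2-isopropyl-3-oxobutanoate 15 (not isolated)
Conditions: Br2 (1.0 equiv), CHCl3, 0 °C to rt; concentrate; neat, 120–130 °C
Reagents that add atoms: none
Why: Classical tetronic acid synthesis from a 2-alkylacetoacetate: bromination followed by HBr-mediated equilibration places bromine on the terminal methyl, and on heating the ester oxygen displaces bromide with loss of ethyl bromide to close the lactone.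

Step 9
Reactants: 16 4-hydroxy-3-(propan-2-yl)furan-2(5H)-one
Product: 17 4-methoxy-3-(propan-2-yl)furan-2(5H)-one
Conditions: Me2SO4, K2CO3, acetone, reflux
Reagents that add atoms: dimethyl sulfate, COS(=O)(=O)OC
Why: O-Alkylation of the vinylogous acid at the 4-oxygen gives the methyl tetronate; any 2-methoxyfuran-4(5H)-one isomer would be removed by chromatography.

Step 10
Reactants: 17 4-methoxy-3-(propan-2-yl)furan-2(5H)-one
Product: 18 (5RS)-4-methoxy-5-(phenylsulfanyl)-3-(propan-2-yl)furan-2(5H)-one
Conditions: LiN(iPr)2 (2.1 equiv), THF, −78 °C; PhSSPh (1.05 equiv), −78 to −20 °C; aq. NH4Cl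
Reagents that add atoms: diphenyl disulfide, c1ccc(cc1)SSc1ccccc1
Why: Methyl tetronates are deprotonated at C5 (γ to the carbonyl, α to the ring oxygen) and the dienolate is sulfenylated at that carbon, C3 being blocked by isopropyl; the second equivalent of base absorbs the more acidic product so that it does not quench unreacted anion.

Step 11
Reactants: 18 (5RS)-4-methoxy-5-(phenylsulfanyl)-3-(propan-2-yl)furan-2(5H)-one
Product: 19 (5RS)-5-(benzenesulfonyl)-4-methoxy-3-(propan-2-yl)furan-2(5H)-one
Conditions: mCPBA (2.3 equiv), CH2Cl2, 0 °C to rt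
Reagents that add atoms: 3-chloroperoxybenzoic acid (mCPBA), OOC(=O)c1cccc(Cl)c1
Why: Peracid oxidation of the sulfide through the sulfoxide to the sulfone, as used to make 3-sulfonylphthalide donors from their sulfides; the electron-poor β-alkoxy enoate double bond is not epoxidised.

Step 12
Reactants: 13 methyl 3-[(1R,6S)-1-methyl-4-oxo-6-(prop-1-en-2-yl)cyclohex-2-en-1-yl]propanoate; 19 (5RS)-5-(benzenesulfonyl)-4-methoxy-3-(propan-2-yl)furan-2(5H)-one
Product: 22 methyl 3-[(1S,2S)-5,8-dihydroxy-7-methoxy-1-methyl-4-oxo-6-(propan-2-yl)-2-(prop-1-en-2-yl)-1,2,3,4-tetrahydronaphthalen-1-yl]propanoate, via Michael adduct enolate 20 (not isolated), via ring C enedione 21 (not isolated)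
Conditions: LiOtBu (3.2 equiv), THF, −78 °C; 19 (1.2 equiv), then 13; −78 °C to rt; degassed 1 M HCl, Ar
Reagents that add atoms: none
Why: Proposed new method: LiOtBu removes the proton at the sulfonyl-bearing C5 of 19 to give a sulfonyl-stabilised 2-oxidofuran, which adds through that carbon to the β-carbon C9 of 13 (bond C9–C11) and gives C8 enolate 20; the enolate acylates the neighbouring lactone carbonyl (bond C8–C14), the bridging alkoxide collapses so that the former ring oxygen stays on C11, lithium benzenesulfinate is expelled to give enedione 21, and two enolisations aromatise ring C to hydroquinone 22. The closest known reaction is the Hauser–Kraus annulation of 3-sulfonylphthalide anions with cyclohexenones and with 4,4-disubstituted cyclohexadienones such as quinone monoketals; what is new is a donor without the fused benzene ring, whose anion is a furanolate instead of an isobenzofuranolate. Ring C closes by a 6-exo-trig Dieckmann-type attack of the C8 enolate on the lactone carbonyl, which the new C9–C11 bond holds within reach. No lasting stereocentre is created: the centres formed at C8, C9 and C11 are erased on aromatisation, and C5 and C10 cannot epimerise under base (C10 has no hydrogen, C5 is β to the ketone); the C10 descriptor returns to S only through ranking. The step needs regiocontrol on the donor (attack through C5, not C3), 1,4- over 1,2-addition, and acylation by the lactone and not by the side-chain ester. The sulfonyl group localises charge at C5 while C3 is blocked by isopropyl, the soft delocalised anion favours conjugate addition, and the side-chain ester could only close a bridged bicyclo[3.3.1] ring whereas the lactone carbonyl is adjacent. The polarity of 19 alone places C11-OH next to C12-OMe and C14-OH next to C13-isopropyl and the C7 ketone.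

Step 13
Reactants: 22 methyl 3-[(1S,2S)-5,8-dihydroxy-7-methoxy-1-methyl-4-oxo-6-(propan-2-yl)-2-(prop-1-en-2-yl)-1,2,3,4-tetrahydronaphthalen-1-yl]propanoate
Product: 23 3-[(1S,2S)-5,8-dihydroxy-7-methoxy-1-methyl-4-oxo-6-(propan-2-yl)-2-(prop-1-en-2-yl)-1,2,3,4-tetrahydronaphthalen-1-yl]propanoic acid
Conditions: LiOH (5 equiv), degassed THF/H2O, Ar, 0 °C to rt; degassed 1 M HCl containing Na2S2O4
Reagents that add atoms: lithium hydroxide (its oxygen becomes the acid hydroxyl), [Li+].[OH-]
Why: Saponification of an unhindered primary methyl ester by acyl–oxygen cleavage; the phenols are only deprotonated and neither stereocentre can epimerise. Oxygen is excluded and dithionite is present at acidification to keep the hydroquinone reduced.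

## Compound list

1 | methacrolein (2-methylprop-2-enal) | C=C(C)C=O | starting material
2 | 2-(triphenyl-λ5-phosphanylidene)propanal | CC(C=O)=P(c1ccccc1)(c1ccccc1)c1ccccc1 | starting material
3 | (2E)-2,4-dimethylpenta-2,4-dienal | O=C/C(C)=C/C(C)=C | intermediate
4 | (3E)-4-methoxybut-3-en-2-one | CO/C=C/C(C)=O | starting material
5 | (2R,5R)-2,5-diphenylpyrrolidine | N1[C@@H](c2ccccc2)CC[C@@H]1c1ccccc1 | starting material
6 | (3E)-4-[(2R,5R)-2,5-diphenylpyrrolidin-1-yl]but-3-en-2-one | CC(=O)/C=C/N1[C@@H](c2ccccc2)CC[C@@H]1c1ccccc1 | intermediate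
7 | (2R,5R)-1-[(1E)-3-{[tert-butyl(dimethyl)silyl]oxy}buta-1,3-dien-1-yl]-2,5-diphenylpyrrolidine | C=C(O[Si](C)(C)C(C)(C)C)/C=C/N1[C@@H](c2ccccc2)CC[C@@H]1c1ccccc1 | intermediate
8 | (1S,2R,6S)-4-{[tert-butyl(dimethyl)silyl]oxy}-2-[(2R,5R)-2,5-diphenylpyrrolidin-1-yl]-1-methyl-6-(prop-1-en-2-yl)cyclohex-3-ene-1-carbaldehyde | C=C(C)[C@@H]1CC(O[Si](C)(C)C(C)(C)C)=C[C@@H](N2[C@@H](c3ccccc3)CC[C@@H]2c2ccccc2)[C@@]1(C)C=O | intermediate
9 | methyl 2-(dimethoxyphosphoryl)acetate | COC(=O)CP(=O)(OC)OC | starting material
10 | methyl (2E)-3-[(1S,2R,6S)-4-{[tert-butyl(dimethyl)silyl]oxy}-2-[(2R,5R)-2,5-diphenylpyrrolidin-1-yl]-1-methyl-6-(prop-1-en-2-yl)cyclohex-3-en-1-yl]prop-2-enoate | C=C(C)[C@@H]1CC(O[Si](C)(C)C(C)(C)C)=C[C@@H](N2[C@@H](c3ccccc3)CC[C@@H]2c2ccccc2)[C@@]1(C)/C=C/C(=O)OC | intermediate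
11 | methyl 3-[(1S,2R,6S)-4-{[tert-butyl(dimethyl)silyl]oxy}-2-[(2R,5R)-2,5-diphenylpyrrolidin-1-yl]-1-methyl-6-(prop-1-en-2-yl)cyclohex-3-en-1-yl]propanoate | C=C(C)[C@@H]1CC(O[Si](C)(C)C(C)(C)C)=C[C@@H](N2[C@@H](c3ccccc3)CC[C@@H]2c2ccccc2)[C@@]1(C)CCC(=O)OC | intermediate
12 | methyl 3-[(1S,2R,6S)-2-[(2R,5R)-2,5-diphenylpyrrolidin-1-yl]-1-methyl-4-oxo-6-(prop-1-en-2-yl)cyclohexyl]propanoate | C=C(C)[C@@H]1CC(=O)C[C@@H](N2[C@@H](c3ccccc3)CC[C@@H]2c2ccccc2)[C@@]1(C)CCC(=O)OC | intermediate
13 | methyl 3-[(1R,6S)-1-methyl-4-oxo-6-(prop-1-en-2-yl)cyclohex-2-en-1-yl]propanoate | C=C(C)[C@@H]1CC(=O)C=C[C@@]1(C)CCC(=O)OC | intermediate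
14 | ethyl 2-acetyl-3-methylbutanoate (ethyl 2-isopropylacetoacetate) | CCOC(=O)C(C(C)C)C(C)=O | starting material
15 | ethyl 4-bromo-2-isopropyl-3-oxobutanoate | CCOC(=O)C(C(C)C)C(=O)CBr | intermediate
16 | 4-hydroxy-3-(propan-2-yl)furan-2(5H)-one | CC(C)C1=C(O)COC1=O | intermediate
17 | 4-methoxy-3-(propan-2-yl)furan-2(5H)-one | CC(C)C1=C(OC)COC1=O | intermediate
18 | (5RS)-4-methoxy-5-(phenylsulfanyl)-3-(propan-2-yl)furan-2(5H)-one | CC(C)C1=C(OC)C(OC1=O)Sc1ccccc1 | intermediate
19 | (5RS)-5-(benzenesulfonyl)-4-methoxy-3-(propan-2-yl)furan-2(5H)-one | CC(C)C1=C(OC)C(OC1=O)S(=O)(=O)c1ccccc1 | intermediate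
20 | methyl 3-[(1S,6S)-2-[2-(benzenesulfonyl)-3-methoxy-5-oxo-4-(propan-2-yl)-2,5-dihydrofuran-2-yl]-1-methyl-4-oxo-6-(prop-1-en-2-yl)cyclohexyl]propanoate, formed as its C8 lithium enolate, epimer mixture at ring C2 and the furanone carbon | C=C(C)[C@@H]1CC(=O)CC(C2(S(=O)(=O)c3ccccc3)OC(=O)C(C(C)C)=C2OC)[C@@]1(C)CCC(=O)OC | intermediate
21 | methyl 3-[(1S,2S)-7-methoxy-1-methyl-4,5,8-trioxo-6-(propan-2-yl)-2-(prop-1-en-2-yl)-1,2,3,4,4a,5,8,8a-octahydronaphthalen-1-yl]propanoate, epimer mixture at C4a and C8a | C=C(C)[C@@H]1CC(=O)C2C(=O)C(C(C)C)=C(OC)C(=O)C2[C@@]1(C)CCC(=O)OC | intermediate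
22 | methyl 3-[(1S,2S)-5,8-dihydroxy-7-methoxy-1-methyl-4-oxo-6-(propan-2-yl)-2-(prop-1-en-2-yl)-1,2,3,4-tetrahydronaphthalen-1-yl]propanoate | C=C(C)[C@@H]1CC(=O)c2c(O)c(C(C)C)c(OC)c(O)c2[C@@]1(C)CCC(=O)OC | intermediate
23 | 3-[(1S,2S)-5,8-dihydroxy-7-methoxy-1-methyl-4-oxo-6-(propan-2-yl)-2-(prop-1-en-2-yl)-1,2,3,4-tetrahydronaphthalen-1-yl]propanoic acid | C=C(C)[C@@H]1CC(=O)c2c(O)c(C(C)C)c(OC)c(O)c2[C@@]1(C)CCC(=O)O | target

## Step count and least certain steps

Total: 13 steps. Longest linear sequence: 8 steps (2, 3, 4, 5, 6, 7, 12, 13). The route is convergent: the enone branch (steps 1–7) and the donor branch (steps 8–11) meet in step 12.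

**Step 12 (key step, proposed new method).** The most likely failure is that conjugate addition stalls or reverts at C9, which is flanked by the quaternary C10, so the donor anion is consumed by lactone opening or self-condensation before ring closure. A monocyclic furanolate also has a second nucleophilic site and has not been shown to behave like a phthalide anion.

Fallback, from 17 and 13, back at 22, using known reaction types in stepwise form:
- 17 is silylated (TBSOTf, Et3N, CH2Cl2, 0 °C) to the 2-silyloxyfuran tert-butyl{[4-methoxy-3-(propan-2-yl)furan-2-yl]oxy}dimethylsilane F1.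
- F1 adds through its free C5 to C9 of 13 in a TBSOTf-catalysed vinylogous Mukaiyama–Michael reaction (CH2Cl2, −78 °C), giving methyl 3-[(1S,6S)-4-{[tert-butyl(dimethyl)silyl]oxy}-2-[3-methoxy-5-oxo-4-(propan-2-yl)-2,5-dihydrofuran-2-yl]-1-methyl-6-(prop-1-en-2-yl)cyclohex-3-en-1-yl]propanoate F2; Lewis-acid activation of the enone replaces the anionic addition.
- Bu4N[Ph3SiF2] (THF, −40 °C) frees the C8 enolate regiospecifically from the silyl enol ether, and Dieckmann acylation of the adjacent lactone closes ring C to methyl 3-[(1S,2S)-8-hydroxy-7-methoxy-1-methyl-4,5-dioxo-6-(propan-2-yl)-2-(prop-1-en-2-yl)-1,2,3,4,4a,5,8,8a-octahydronaphthalen-1-yl]propanoate F3.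
- MnO2 (CH2Cl2) oxidises the allylic C11 carbinol of F3 to enedione 21, which enolises to 22.

**Step 4.** The most likely failure is leakage between endo and exo modes or weak shielding by the auxiliary. Either lowers the enantiomeric purity of 13, because the temporary C9 centre that records the mode is discarded. The trisubstituted double bond is also a slow dienophile, which gives the distal 4,5-double bond and the carbonyl group of 3 a chance to react.

Fallback, from 3 and 4, back at 13, with control moved from the diene to a catalyst that binds the formyl group: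
- 4 is condensed with benzylamine to (3Z)-4-(benzylamino)but-3-en-2-one F4, N-acylated (NaN(SiMe3)2, ClCO2Me) to methyl benzyl[(1E)-3-oxobut-1-en-1-yl]carbamate F5, and silylated (KN(SiMe3)2, TBSCl) to methyl benzyl[(1E)-3-{[tert-butyl(dimethyl)silyl]oxy}buta-1,3-dien-1-yl]carbamate F6.
- F6 and 3 are combined under (salen)CrSbF6 (salen = N,N'-bis(3,5-di-tert-butylsalicylidene)cyclohexane-1,2-diamine dianion, antipode chosen for the 5S,10S series; 4 Å sieves, CH2Cl2, −40 °C). This enantioselective Diels–Alder reaction is known for 1-carbamato-3-silyloxybutadienes with α-substituted acroleins and should give methyl benzyl[(1R,5S,6S)-3-{[tert-butyl(dimethyl)silyl]oxy}-6-formyl-6-methyl-5-(prop-1-en-2-yl)cyclohex-2-en-1-yl]carbamate F7. The catalyst selects the dienophile face at the carbonyl, so the endo/exo ratio no longer affects enantiopurity and the formyl-bearing double bond is the activated one.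
- The reactions of steps 5 and 6 then give methyl (2E)-3-[(1S,2R,6S)-2-[benzyl(methoxycarbonyl)amino]-4-{[tert-butyl(dimethyl)silyl]oxy}-1-methyl-6-(prop-1-en-2-yl)cyclohex-3-en-1-yl]prop-2-enoate F8 and methyl 3-[(1S,2R,6S)-2-[benzyl(methoxycarbonyl)amino]-4-{[tert-butyl(dimethyl)silyl]oxy}-1-methyl-6-(prop-1-en-2-yl)cyclohex-3-en-1-yl]propanoate F9.
- Aq. HF in MeCN followed by DBU removes the silyl group and expels the carbamate to give 13.

**Step 5.** The most likely failure is sluggish olefination of the neopentyl aldehyde, which sits between the quaternary centre and the bulky pyrrolidine; forcing conditions would bring desilylation and premature β-elimination.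

Fallback, from 8, back at 13; it also replaces step 6:
- Aq. HF in MeCN converts 8 into (1R,6S)-1-methyl-4-oxo-6-(prop-1-en-2-yl)cyclohex-2-ene-1-carbaldehyde F10, in which the formyl group is far less shielded.
- A reductive Knoevenagel alkylation (2,2-dimethyl-1,3-dioxane-4,6-dione, diethyl 2,6-dimethyl-1,4-dihydropyridine-3,5-dicarboxylate, cat. L-proline, EtOH, rt) gives 2,2-dimethyl-5-{[(1R,6S)-1-methyl-4-oxo-6-(prop-1-en-2-yl)cyclohex-2-en-1-yl]methyl}-1,3-dioxane-4,6-dione F11. The alkylidene intermediate is much more electrophilic than the ring enone, so hydride transfer should be selective.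
- Heating F11 in MeOH/pyridine opens the dioxanedione, and decarboxylation of the half-ester gives 13.

**Step 13.** The most likely failure is aerial oxidation of the hydroquinone phenoxide to the methoxyquinone during the basic stage, followed by attack of hydroxide on that quinone.

Fallback, from 13, back at 23, reversing the last two operations:
- 13 is saponified (LiOH, THF/H2O), where nothing is air-sensitive, to 3-[(1R,6S)-1-methyl-4-oxo-6-(prop-1-en-2-yl)cyclohex-2-en-1-yl]propanoic acid F12.
- The annulation of step 12 is run on the lithium carboxylate of F12 with one further equivalent of LiOtBu; acidic work-up under argon gives 23 directly, so the hydroquinone never meets aqueous hydroxide.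

## Further compounds

F1 | step 12 | tert-butyl{[4-methoxy-3-(propan-2-yl)furan-2-yl]oxy}dimethylsilane | CC(C)c1c(OC)coc1O[Si](C)(C)C(C)(C)C
F2 | step 12 | methyl 3-[(1S,6S)-4-{[tert-butyl(dimethyl)silyl]oxy}-2-[3-methoxy-5-oxo-4-(propan-2-yl)-2,5-dihydrofuran-2-yl]-1-methyl-6-(prop-1-en-2-yl)cyclohex-3-en-1-yl]propanoate (epimer mixture at ring C2 and the furanone carbon) | C=C(C)[C@@H]1CC(O[Si](C)(C)C(C)(C)C)=CC(C2OC(=O)C(C(C)C)=C2OC)[C@@]1(C)CCC(=O)OC
F3 | step 12 | methyl 3-[(1S,2S)-8-hydroxy-7-methoxy-1-methyl-4,5-dioxo-6-(propan-2-yl)-2-(prop-1-en-2-yl)-1,2,3,4,4a,5,8,8a-octahydronaphthalen-1-yl]propanoate (epimer mixture at C4a, C8 and C8a) | C=C(C)[C@@H]1CC(=O)C2C(=O)C(C(C)C)=C(OC)C(O)C2[C@@]1(C)CCC(=O)OC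
F4 | step 4 | (3Z)-4-(benzylamino)but-3-en-2-one | CC(=O)/C=C\NCc1ccccc1
F5 | step 4 | methyl benzyl[(1E)-3-oxobut-1-en-1-yl]carbamate | COC(=O)N(Cc1ccccc1)/C=C/C(C)=O
F6 | step 4 | methyl benzyl[(1E)-3-{[tert-butyl(dimethyl)silyl]oxy}buta-1,3-dien-1-yl]carbamate | COC(=O)N(Cc1ccccc1)/C=C/C(=C)O[Si](C)(C)C(C)(C)C
F7 | step 4 | methyl benzyl[(1R,5S,6S)-3-{[tert-butyl(dimethyl)silyl]oxy}-6-formyl-6-methyl-5-(prop-1-en-2-yl)cyclohex-2-en-1-yl]carbamate | C=C(C)[C@@H]1CC(O[Si](C)(C)C(C)(C)C)=C[C@@H](N(Cc2ccccc2)C(=O)OC)[C@@]1(C)C=O
F8 | step 4 | methyl (2E)-3-[(1S,2R,6S)-2-[benzyl(methoxycarbonyl)amino]-4-{[tert-butyl(dimethyl)silyl]oxy}-1-methyl-6-(prop-1-en-2-yl)cyclohex-3-en-1-yl]prop-2-enoate | C=C(C)[C@@H]1CC(O[Si](C)(C)C(C)(C)C)=C[C@@H](N(Cc2ccccc2)C(=O)OC)[C@@]1(C)/C=C/C(=O)OC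
F9 | step 4 | methyl 3-[(1S,2R,6S)-2-[benzyl(methoxycarbonyl)amino]-4-{[tert-butyl(dimethyl)silyl]oxy}-1-methyl-6-(prop-1-en-2-yl)cyclohex-3-en-1-yl]propanoate | C=C(C)[C@@H]1CC(O[Si](C)(C)C(C)(C)C)=C[C@@H](N(Cc2ccccc2)C(=O)OC)[C@@]1(C)CCC(=O)OC
F10 | step 5 | (1R,6S)-1-methyl-4-oxo-6-(prop-1-en-2-yl)cyclohex-2-ene-1-carbaldehyde | C=C(C)[C@@H]1CC(=O)C=C[C@@]1(C)C=O
F11 | step 5 | 2,2-dimethyl-5-{[(1R,6S)-1-methyl-4-oxo-6-(prop-1-en-2-yl)cyclohex-2-en-1-yl]methyl}-1,3-dioxane-4,6-dione | C=C(C)[C@@H]1CC(=O)C=C[C@@]1(C)CC1C(=O)OC(C)(C)OC1=O
F12 | step 13 | 3-[(1R,6S)-1-methyl-4-oxo-6-(prop-1-en-2-yl)cyclohex-2-en-1-yl]propanoic acid | C=C(C)[C@@H]1CC(=O)C=C[C@@]1(C)CCC(=O)O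
A1 | alternative 1 | 7,9-dimethoxy-5-methyl-2-oxo-8-(propan-2-yl)-2,3,4,5-tetrahydro-1-benzoxepine-6-carbaldehyde | O=Cc1c(OC)c(C(C)C)c(OC)c2OC(=O)CCC(C)c12
A2 | alternative 1 | prop-2-en-1-yl (2E)-4-methylpenta-2,4-dienoate | C=C(C)/C=C/C(=O)OCC=C
A3 | alternative 1 | ring B cycloadduct: allyl ester at C6, hydroxyl at C7, methyl ethers at C12 and C14, C3 acyl group closed onto the C11 oxygen as a seven-membered lactone (configuration as in the SMILES) | C=C(C)[C@@H]1[C@@H](C(=O)OCC=C)[C@@H](O)c2c(OC)c(C(C)C)c(OC)c3c2[C@@]1(C)CCC(=O)O3
A4 | alternative 2 | tert-butyl 3-[(1S,4R,6S)-4-{[tert-butyl(dimethyl)silyl]oxy}-2-[1-hydroxy-2-methoxy-4-oxo-3-(propan-2-yl)cyclobut-2-en-1-yl]-1-methyl-6-(prop-1-en-2-yl)cyclohex-2-en-1-yl]propanoate | C=C(C)[C@@H]1C[C@@H](O[Si](C)(C)C(C)(C)C)C=C(C2(O)C(=O)C(C(C)C)=C2OC)[C@@]1(C)CCC(=O)OC(C)(C)C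
A5 | alternative 2 | tert-butyl 3-[(1S,2S,4R)-4-{[tert-butyl(dimethyl)silyl]oxy}-5,8-dihydroxy-7-methoxy-1-methyl-6-(propan-2-yl)-2-(prop-1-en-2-yl)-1,2,3,4-tetrahydronaphthalen-1-yl]propanoate | C=C(C)[C@@H]1C[C@@H](O[Si](C)(C)C(C)(C)C)c2c(O)c(C(C)C)c(OC)c(O)c2[C@@]1(C)CCC(=O)OC(C)(C)C
A6 | alternative 3 | 2-methylcyclohex-2-en-1-one | CC1=CCCCC1=O
A7 | alternative 3 | isopropenylmagnesium bromide | C=C(C)[Mg]Br
A8 | alternative 3 | tert-butyl prop-2-enoate | C=CC(=O)OC(C)(C)C
A9 | alternative 3 | tert-butyl 3-[(1S,6S)-1-methyl-2-oxo-6-(prop-1-en-2-yl)cyclohexyl]propanoate | C=C(C)[C@@H]1CCCC(=O)[C@@]1(C)CCC(=O)OC(C)(C)C
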